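**Retrosynthetic overview**

1. Cut at the bond from the enone carbonyl carbon to C1' of ring A. The acyl donor is the ring B cinnamic N-methoxy-N-methylamide (E-alkene, silyl-protected phenol, prenyl in place); the acceptor is ring A masked as 2-methyl-5-prenyl-4H-pyran-4-one.
2. Enabling feature: ring A reads C1'(acyl)–C2'(OH)–C3'(H)–C4'(OH)–C5'(prenyl)–C6'(H), which is the pyranone atom for atom. The acidic 2-methyl carbon is C1', C2 with ring oxygen O1 is C2'–OH, C3–H is C3', C4=O is C4'–OH, C5–prenyl is C5', and C6–H (aldehyde level) is C6'.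
3. Key step (one flask): lateral acylation of the lithiated pyranone methyl group by the amide, then hydroxide ring opening, aldol closure C1'–C6' and aromatisation to ring A, with loss of the silyl group. Ring A needs no protecting group and no regiochemical decision.
4. Amide: 4-hydroxybenzaldehyde, ortho C-prenylation, silylation, Horner–Wadsworth–Emmons olefination. Pyranone: allomaltol, triflation, Stille prenylation.
5. Ring order: ring B and the pyranone ring are bought; the carbocyclic ring A is formed last, from the pyranone ring, in step 6.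

Key step: step 6

Remark: 5-hydroxy-2-methyl-4H-pyran-4-one (allomaltol) is taken as a catalogue compound; prenyl stands for 3-methylbut-2-en-1-yl and primed locants refer to ring A.

**Route**

Step 1
Reactants: 1 4-hydroxybenzaldehyde
Product: 2 4-hydroxy-3-(3-methylbut-2-en-1-yl)benzaldehyde
Conditions: prenyl bromide, 10% aq. KOH, rt
Reagents that add atoms: prenyl bromide (1-bromo-3-methylbut-2-ene), CC(C)=CCBr
Why: C-alkylation of the ambident phenoxide, which in water (oxygen shielded by hydrogen bonding) and with the para position blocked by the formyl group goes to the ortho carbon, is the established direct prenylation of this aldehyde, and no stereocentre is formed.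

Step 2
Reactants: 2 4-hydroxy-3-(3-methylbut-2-en-1-yl)benzaldehyde
Product: 3 4-[(tert-butyldimethylsilyl)oxy]-3-(3-methylbut-2-en-1-yl)benzaldehyde
Conditions: TBSCl, imidazole, DMF, rt
Reagents that add atoms: tert-butyldimethylsilyl chloride (TBSCl), CC(C)(C)[Si](C)(C)Cl
Why: standard silyl ether formation on a phenol, which keeps the later cinnamoyl carbonyl electrophilic (no phenoxide) and gives a group that hydroxide removes in step 6.

Step 3
Reactants: 3 4-[(tert-butyldimethylsilyl)oxy]-3-(3-methylbut-2-en-1-yl)benzaldehyde
Product: 4 (2E)-3-{4-[(tert-butyldimethylsilyl)oxy]-3-(3-methylbut-2-en-1-yl)phenyl}-N-methoxy-N-methylprop-2-enamide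
Conditions: (EtO)2P(O)CH2C(O)N(OMe)Me, NaH, THF, 0 °C to rt
Reagents that add atoms: diethyl {2-[methoxy(methyl)amino]-2-oxoethyl}phosphonate, CCOP(=O)(CC(=O)N(C)OC)OCC
Why: Horner–Wadsworth–Emmons olefination with an amide-stabilised phosphonate carbanion, whose reversible addition and anti-selective elimination should give the E-alkene and installs the N-methoxy-N-methylamide needed as acyl donor in step 6.

Step 4
Reactants: 5 5-hydroxy-2-methyl-4H-pyran-4-one (allomaltol)
Product: 6 6-methyl-4-oxo-4H-pyran-3-yl trifluoromethanesulfonate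
Conditions: Tf2O, pyridine, CH2Cl2, -10 to 0 °C
Reagents that add atoms: trifluoromethanesulfonic anhydride, O=S(=O)(OS(=O)(=O)C(F)(F)F)C(F)(F)F
Why: O-sulfonylation of the acidic, phenol-like enolic 5-hydroxyl (triflate formation, standard for 3-hydroxy-4-pyranones) turns the C5–O bond into a cross-coupling handle.

Step 5
Reactants: 6 6-methyl-4-oxo-4H-pyran-3-yl trifluoromethanesulfonate
Product: 7 2-methyl-5-(3-methylbut-2-en-1-yl)-4H-pyran-4-one
Conditions: Bu3SnCH2CH=CMe2, Pd(PPh3)4 (5 mol%), LiCl, DMF, 80 °C
Reagents that add atoms: tributyl(3-methylbut-2-en-1-yl)stannane, CCCC[Sn](CCCC)(CCCC)CC=C(C)C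
Why: Stille coupling, in which oxidative addition of the electron-poor enol triflate to zerovalent palladium, transmetalation of the allylic stannane and reductive elimination at the unhindered primary terminus should place the linear prenyl group at C5.

Step 6
Reactants: 7 2-methyl-5-(3-methylbut-2-en-1-yl)-4H-pyran-4-one; 4 (2E)-3-{4-[(tert-butyldimethylsilyl)oxy]-3-(3-methylbut-2-en-1-yl)phenyl}-N-methoxy-N-methylprop-2-enamide
Product: 12 stipulin (2E)-1-[2,4-dihydroxy-5-(3-methylbut-2-en-1-yl)phenyl]-3-[4-hydroxy-3-(3-methylbut-2-en-1-yl)phenyl]prop-2-en-1-one, via lithium dienolate 8 (not isolated), via silylated acylmethylpyranone 9 (not isolated), via desilylated acylmethylpyranone 10 (not isolated), via open-chain triketo aldehyde 11 (not isolated)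
Conditions: LiN(SiMe3)2, THF, -78 °C; 4, -78 to 0 °C; then 2 M KOH, MeOH–H2O, 40 °C; 1 M HCl to pH 6, 0 °C
Reagents that add atoms: none
Why: Proposed new method: the 2-methyl group of 7 is the γ-position of a vinylogous ester, so LiN(SiMe3)2 gives the cross-conjugated dienolate 8, which reacts at its exocyclic carbon (this restores the pyranone π-system) with the amide carbonyl of 4 in a vinylogous Claisen condensation; the chelated tetrahedral adduct stops over-addition and collapses on addition of aqueous KOH to ketone 9, in which the bond between the enone carbonyl carbon and the future C1' exists. Hydroxide then cleaves the aryl silyl ether (10) and adds to C6, the only unsubstituted β-position of the pyranone, so that the ring opens to the 3,5,7-triketo aldehyde chain 11 (the added oxygen leaves again as water in the next event). The doubly activated methylene carbon between the cinnamoyl carbonyl and the C2' carbonyl attacks the formyl carbon in a 6-exo-trig Knoevenagel-type aldol closure, and loss of water with enolisation of the two ring carbonyls gives the aromatic ring A, which makes the sequence irreversible. The closest known reaction types are the lateral acylation of 2-methyl-4-pyranones and 2-methylchromones through their lithium dienolates, the alkali-induced conversion of 2,6-dimethyl-4-pyranone into orcinol, the pyrylium-to-phenol ring transformation and the aldol aromatisation of β-polyketone chains in biomimetic polyketide synthesis; their merger in one flask on a 6-unsubstituted pyranone that carries an enone is what is new. No stereocentre is formed and the E-alkene of 4 is carried through unchanged, the trans-enone being the thermodynamic isomer under the basic conditions. The step needs carbonyl over conjugate attack on 4, which the weak Michael acceptor character of the electron-rich cinnamamide should secure, and aldol closure over retro-Claisen loss of formate or Michael closure onto the enone, which the six-membered closure onto an aldehyde-level carbon and the phenoxide-deactivated enone should secure; the substitution pattern of ring A needs no control because every ring atom is already in place in 7.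

**Compound list**

1 | 4-hydroxybenzaldehyde | O=Cc1ccc(O)cc1 | starting material
2 | 4-hydroxy-3-(3-methylbut-2-en-1-yl)benzaldehyde | CC(C)=CCc1cc(C=O)ccc1O | intermediate
3 | 4-[(tert-butyldimethylsilyl)oxy]-3-(3-methylbut-2-en-1-yl)benzaldehyde | CC(C)=CCc1cc(C=O)ccc1O[Si](C)(C)C(C)(C)C | intermediate
4 | (2E)-3-{4-[(tert-butyldimethylsilyl)oxy]-3-(3-methylbut-2-en-1-yl)phenyl}-N-methoxy-N-methylprop-2-enamide | CC(C)=CCc1cc(/C=C/C(=O)N(C)OC)ccc1O[Si](C)(C)C(C)(C)C | intermediate
5 | 5-hydroxy-2-methyl-4H-pyran-4-one (allomaltol) | CC1=CC(=O)C(O)=CO1 | starting material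
6 | 6-methyl-4-oxo-4H-pyran-3-yl trifluoromethanesulfonate | CC1=CC(=O)C(OS(=O)(=O)C(F)(F)F)=CO1 | intermediate
7 | 2-methyl-5-(3-methylbut-2-en-1-yl)-4H-pyran-4-one | CC1=CC(=O)C(CC=C(C)C)=CO1 | intermediate
8 | lithium 2-methylidene-5-(3-methylbut-2-en-1-yl)-2H-pyran-4-olate (lithium dienolate of 7; not isolated) | [Li+].[O-]C1=CC(=C)OC=C1CC=C(C)C | intermediate
9 | 2-[(3E)-4-{4-[(tert-butyldimethylsilyl)oxy]-3-(3-methylbut-2-en-1-yl)phenyl}-2-oxobut-3-en-1-yl]-5-(3-methylbut-2-en-1-yl)-4H-pyran-4-one (not isolated) | CC(C)=CCc1cc(/C=C/C(=O)CC2=CC(=O)C(CC=C(C)C)=CO2)ccc1O[Si](C)(C)C(C)(C)C | intermediate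
10 | 2-[(3E)-4-[4-hydroxy-3-(3-methylbut-2-en-1-yl)phenyl]-2-oxobut-3-en-1-yl]-5-(3-methylbut-2-en-1-yl)-4H-pyran-4-one (not isolated) | CC(C)=CCc1cc(/C=C/C(=O)CC2=CC(=O)C(CC=C(C)C)=CO2)ccc1O | intermediate
11 | (1Z,8E)-1-hydroxy-9-[4-hydroxy-3-(3-methylbut-2-en-1-yl)phenyl]-2-(3-methylbut-2-en-1-yl)nona-1,8-diene-3,5,7-trione (hydroxymethylene tautomer of the 3,5,7-trioxo aldehyde; not isolated) | O/C=C(/CC=C(C)C)C(=O)CC(=O)CC(=O)/C=C/c1ccc(O)c(CC=C(C)C)c1 | intermediate
12 | stipulin, (2E)-1-[2,4-dihydroxy-5-(3-methylbut-2-en-1-yl)phenyl]-3-[4-hydroxy-3-(3-methylbut-2-en-1-yl)phenyl]prop-2-en-1-one | CC(C)=CCc1cc(/C=C/C(=O)c2cc(CC=C(C)C)c(O)cc2O)ccc1O | target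

**Step count**

Total: 6 steps. Longest linear sequence: 4 steps (steps 1, 2, 3 and 6); the pyranone branch is steps 4, 5 and 6.

**Steps most likely to fail**

Step 6. The dienolate may add to the cinnamamide in conjugate fashion instead of at the carbonyl. After ring opening, the chain may lose its formyl carbon by retro-Claisen cleavage, may close by Michael addition onto the enone, or may re-close to the pyranone on acidification instead of undergoing the aldol aromatisation. The fallback uses known reaction types only, sets out from 4 and returns at 12, and carries ring A at the dihydroresorcinol oxidation level. Commercial 3-ethoxycyclohex-2-en-1-one is deprotonated at C6 (LiN(iPr)2, THF, -78 °C) and alkylated with prenyl bromide (Stork–Danheiser alkylation) to 3-ethoxy-6-(3-methylbut-2-en-1-yl)cyclohex-2-en-1-one F1. Mild hydrolysis (1 M HCl, THF, rt) should give 4-(3-methylbut-2-en-1-yl)cyclohexane-1,3-dione F2. Its dianion (2.2 equiv LiN(iPr)2, THF–DMPU, -78 to 0 °C; second deprotonation at the unsubstituted C6) is acylated by 4 (γ-acylation of a β-diketone dianion) to 4-[(2E)-3-{4-[(tert-butyldimethylsilyl)oxy]-3-(3-methylbut-2-en-1-yl)phenyl}prop-2-enoyl]-6-(3-methylbut-2-en-1-yl)cyclohexane-1,3-dione F3. DDQ in dioxane should dehydrogenate the acyl dione ring to (2E)-3-{4-[(tert-butyldimethylsilyl)oxy]-3-(3-methylbut-2-en-1-yl)phenyl}-1-[2,4-dihydroxy-5-(3-methylbut-2-en-1-yl)phenyl]prop-2-en-1-one F4, and Bu4NF buffered with AcOH (THF, 0 °C) should then give 12.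

Step 5. Coupling may occur through the tertiary terminus of the prenyl unit (reverse-prenyl isomer), or the pyranone triflate may be consumed by slow oxidative addition and hydrolysis. The fallback sets out from 6 and returns at 7. Stille coupling with allyltributylstannane (Pd(PPh3)4, LiCl, DMF, 80 °C), which has no regiochemical ambiguity, should give 2-methyl-5-(prop-2-en-1-yl)-4H-pyran-4-one F5. Cross-metathesis with excess 2-methylbut-2-ene (second-generation Grubbs catalyst, CH2Cl2, 40 °C) should convert the allyl into the prenyl group of 7.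

Step 1. O-alkylation and double alkylation of the phenoxide may compete with ortho C-alkylation, and conversion may stay low. The fallback sets out from 1 and returns at 2. Tsuji–Trost O-alkylation with tert-butyl 2-methylbut-3-en-2-yl carbonate (Pd(PPh3)4, THF, 0 °C) should give the branched ether 4-[(2-methylbut-3-en-2-yl)oxy]benzaldehyde F6. Aromatic Claisen rearrangement (N,N-diethylaniline, heat), with the para position blocked, should deliver the linear prenyl group to the ortho carbon and give 2.

**Further compounds**

F1 | step 6 | 3-ethoxy-6-(3-methylbut-2-en-1-yl)cyclohex-2-en-1-one (racemic) | CCOC1=CC(=O)C(CC=C(C)C)CC1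
F2 | step 6 | 4-(3-methylbut-2-en-1-yl)cyclohexane-1,3-dione (racemic) | O=C1CC(=O)C(CC=C(C)C)CC1
F3 | step 6 | 4-[(2E)-3-{4-[(tert-butyldimethylsilyl)oxy]-3-(3-methylbut-2-en-1-yl)phenyl}prop-2-enoyl]-6-(3-methylbut-2-en-1-yl)cyclohexane-1,3-dione (one enol tautomer, racemic) | CC(C)=CCC1CC(C(=O)/C=C/c2ccc(O[Si](C)(C)C(C)(C)C)c(CC=C(C)C)c2)=C(O)CC1=O
F4 | step 6 | (2E)-3-{4-[(tert-butyldimethylsilyl)oxy]-3-(3-methylbut-2-en-1-yl)phenyl}-1-[2,4-dihydroxy-5-(3-methylbut-2-en-1-yl)phenyl]prop-2-en-1-one | CC(C)=CCc1cc(/C=C/C(=O)c2cc(CC=C(C)C)c(O)cc2O)ccc1O[Si](C)(C)C(C)(C)C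
F5 | step 5 | 2-methyl-5-(prop-2-en-1-yl)-4H-pyran-4-one | CC1=CC(=O)C(CC=C)=CO1
F6 | step 1 | 4-[(2-methylbut-3-en-2-yl)oxy]benzaldehyde | C=CC(C)(C)Oc1ccc(C=O)cc1
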